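Numbering (elemane): the ring is C5[C4(=C3H2)C15H2OH]–C6(OH)–C7[C11(=C13H2)C12O2H]–C8(O-acyl)–C9H2–C10(C14H3)(C1H=C2H2). The vinyl group, C4, O6, C11 and O8 all lie on one face and only the methyl group lies on the other.
End game: the Z-enoate comes from a Still–Gennari olefination on an O8 phosphonopropionate. O6 and H7 come from an O8–H-directed epoxide of C6=C7 that is opened by palladium/formate hydrogenolysis. C11–C13 come from a Stille coupling at a C7 vinyl bromide.
C4 is carried as the carbonyl of a lactone bridge. Double Me3SiCH2 addition with Peterson elimination, then epoxidation and desilylation, turns it into C(=CH2)CH2OH. The vinyl group comes from a formyl group by Wittig reaction.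
Key disconnection: C8–C9 and C5–C10 by [4+2] of 5-bromo-2-pyrone (1; supplies C4–C8 and O8) and methacrolein (2; supplies C1, C9, C10, C14). The enabling feature is that O8 on C8 and carbon C4 on C5 are 1,4-related and cis on the cyclohexane. They can therefore be one –O–C(=O)– bridge, which is O1–C2 of a 2-pyrone whose C3–C6 are C5–C8, while the C9H2–C10(Me)(C1) edge is a 1,1-disubstituted enal.
Ring order: the pyrone ring is bought and temporary. The cyclohexane is the only and last carbocycle and is closed in step 1. The lactone bridge is opened in step 3, and an epoxide serves as a further temporary ring in steps 9–13.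

Key step: step 1

Assumption: the sense of induction of the oxazaborolidinium catalyst with a 2-pyrone diene cannot be taken from precedent, so the catalyst from (S)-diphenylprolinol is written and its mirror image is to be used if a first run shows the opposite sense.

Step 1
Reactants: 1 5-bromo-2H-pyran-2-one; 2 methacrolein
Product: 3 (1R,4R,5S)-7-bromo-5-methyl-3-oxo-2-oxabicyclo[2.2.2]oct-7-ene-5-carbaldehyde (exo adduct: formyl on the side of the lactone bridge)
Conditions: (S)-1-(2-methylphenyl)-3,3-diphenyltetrahydro-1H,3H-pyrrolo[1,2-c][1,3,2]oxazaborole (20 mol %), HN(SO2CF3)2 (20 mol %), CH2Cl2, −40 to −20 °C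
Reagents that add atoms: none
Why: Proposed new method: the protonated oxazaborolidine binds the formyl oxygen of s-trans methacrolein and lowers its LUMO, so that a concerted, asynchronous normal-demand [4+2] cycloaddition across C3 and C6 of the weakly aromatic pyrone should run far below the temperature of CO2 loss; the closest known reactions are the thermal cycloadditions of 3- and 5-halo-2-pyrones to acrolein and acrylates and the oxazaborolidinium-catalysed exo additions of methacrolein to cyclopentadiene. The cyclohexene ring is closed intermolecularly by suprafacial formation of the C8–C9 and C5–C10 bonds in one event, and the old pyrone O–C(=O) unit is left as a bridge over one face (2-oxabicyclo[2.2.2]octene). C5 and C8 are fixed relative to each other by this bridge (O8 and C4 must be cis), and C10 is fixed by the exo transition state, in which the small methyl group lies under the C6=C7(Br) edge and the bulky boron-bound formyl group under the flat, unsubstituted O–C=O edge, so that the future vinyl carbon ends on the face of O8 and C4. The absolute sense comes from the catalyst, whose aryl group covers one face of the bound enal. Regioselectivity is needed and is secured by the substrate, because the bromine (a para director at pyrone C5) and the C2 carbonyl both enlarge the HOMO coefficient at pyrone C6, which therefore bonds to the CH2 terminus. The bromine stays as the handle for C11, C4 stays at the carboxyl level and C6=C7 stays for the later oxygenation.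

Step 2
Reactants: 3 exo bromolactone aldehyde
Product: 4 (1R,4R,5R)-7-bromo-5-ethenyl-5-methyl-2-oxabicyclo[2.2.2]oct-7-en-3-one
Conditions: Ph3PCH3Br, KN(SiMe3)2, THF, −78 to 0 °C
Reagents that add atoms: methyltriphenylphosphonium bromide, C[P+](c1ccccc1)(c1ccccc1)c1ccccc1.[Br-]
Why: Wittig methylenation, in which the non-enolizable neopentyl aldehyde should react with the unstabilized ylide well below the temperature at which the bridged lactone is attacked, and no stereocentre is touched.

Step 3
Reactants: 4 vinyl bromolactone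
Product: 6 (1R,4R,5R)-2-bromo-5-ethenyl-5-methyl-4-[3-(trimethylsilyl)prop-1-en-2-yl]cyclohex-2-en-1-ol, via bis(silylmethyl)carbinol 5 (not isolated)
Conditions: Me3SiCH2MgCl (5 equiv), CeCl3 (5 equiv), THF, −78 °C to rt; aqueous work-up; then silica gel, CH2Cl2, rt
Reagents that add atoms: (trimethylsilyl)methylmagnesium chloride, C[Si](C)(C)C[Mg]Cl
Why: Ester-to-allylsilane conversion (double 1,2-addition of the non-basic organocerium reagent, then Peterson elimination), which opens the strained allylic lactone bridge at C4, releases O8–H with its configuration intact and gives C4 both missing carbons C3 and C15, the vinyl bromide being inert.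

Step 4
Reactants: 6 allylsilane alcohol
Product: 8 (1R,4R,5R)-2-bromo-5-ethenyl-4-(3-hydroxyprop-1-en-2-yl)-5-methylcyclohex-2-en-1-ol, via epoxysilane 7 (not isolated)
Conditions: mCPBA (1.05 equiv), CH2Cl2, −20 °C; then AcOH (cat.), THF–H2O, rt
Reagents that add atoms: 3-chloroperoxybenzoic acid, O=C(OO)c1cccc(Cl)c1
Why: Prilezhaev epoxidation should take the allylsilane, the most electron-rich of the three alkenes, and the beta-silyl epoxide collapses under mild acid by a Peterson-type 1,2-elimination to the 2-substituted allylic alcohol, so that the transient stereocentre at C4 is erased.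

Step 5
Reactants: 8 bromo diol
Product: 9 (1R,4R,5R)-2-bromo-4-{3-[(tert-butyldimethylsilyl)oxy]prop-1-en-2-yl}-5-ethenyl-5-methylcyclohex-2-en-1-ol
Conditions: t-BuMe2SiCl (1.05 equiv), imidazole, CH2Cl2, 0 °C
Reagents that add atoms: tert-butyldimethylsilyl chloride, CC(C)(C)[Si](C)(C)Cl
Why: Chemoselective silylation, since the unhindered primary allylic alcohol reacts much faster than the secondary C8 alcohol next to the vinyl bromide, which must stay free as the later directing group.

Step 6
Reactants: 10 propiolic acid; 11 2-(trimethylsilyl)ethanol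
Product: 12 2-(trimethylsilyl)ethyl prop-2-ynoate
Conditions: DCC, DMAP (cat.), CH2Cl2, 0 °C
Reagents that add atoms: none
Why: Steglich esterification gives the fluoride-labile ester that will mask C12.

Step 7
Reactants: 12 2-(trimethylsilyl)ethyl prop-2-ynoate
Product: 13 2-(trimethylsilyl)ethyl 2-(tributylstannyl)prop-2-enoate
Conditions: n-Bu3SnH, Pd(PPh3)4 (2 mol %), THF, 0 °C
Reagents that add atoms: tributylstannane, CCCC[SnH](CCCC)CCCC
Why: Palladium-catalysed syn hydrostannylation of an alkynoate places tin on the carbon alpha to the ester (hydride goes to the electrophilic beta carbon), which gives the 1-carboalkoxyvinyl nucleophile needed for C11.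

Step 8
Reactants: 9 bromo alcohol silyl ether; 13 stannyl acrylate
Product: 14 2-(trimethylsilyl)ethyl 2-[(3R,4R,6R)-3-{3-[(tert-butyldimethylsilyl)oxy]prop-1-en-2-yl}-4-ethenyl-6-hydroxy-4-methylcyclohex-1-en-1-yl]prop-2-enoate
Conditions: Pd2(dba)3 (5 mol %), AsPh3 (20 mol %), CuI (20 mol %), DMF, 45 °C
Reagents that add atoms: none
Why: Stille coupling (copper-assisted, with a soft arsine ligand for a hindered 1-substituted vinylstannane) joins C7 to C11 without moving the ring alkene, and neither the free allylic alcohol nor the allyl silyl ether ionizes with zerovalent palladium.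

Step 9
Reactants: 14 dienyl ester alcohol
Product: 15 syn-epoxy alcohol of 14 with the C6–C7 epoxide on the face of O8 (elemane numbering 5R,6S,7R,8R,10R)
Conditions: VO(acac)2 (5 mol %), t-BuOOH (decane), CH2Cl2, 0 °C
Reagents that add atoms: tert-butyl hydroperoxide, CC(C)(C)OO
Why: Hydroxyl-directed epoxidation of a cyclic allylic alcohol, in which the vanadium alkoxide of O8 delivers oxygen to C6=C7 on its own face, setting C6 (O6 cis to O8 and C4) and leaving the electron-poor acrylate, the vinyl group and the undirected 1,1-disubstituted alkene alone.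

Step 10
Reactants: 16 bis(2,2,2-trifluoroethyl) phosphite; 17 benzyl 2-bromopropanoate (racemic)
Product: 18 benzyl 2-[bis(2,2,2-trifluoroethoxy)phosphoryl]propanoate (racemic)
Conditions: NaH, THF, 0 °C to rt
Reagents that add atoms: none
Why: Michaelis–Becker alkylation of the sodium phosphite with the alpha-bromo ester by SN2 displacement gives the Z-selective phosphonate, whose own stereocentre is lost later.

Step 11
Reactants: 18 benzyl phosphonopropanoate
Product: 19 2-[bis(2,2,2-trifluoroethoxy)phosphoryl]propanoic acid (racemic)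
Conditions: H2 (1 atm), Pd/C (10 wt %), EtOAc, rt
Reagents that add atoms: none
Why: Hydrogenolysis of the benzyl ester frees the acid without hydroxide, which would attack the labile trifluoroethyl phosphonate esters.

Step 12
Reactants: 15 syn-epoxy alcohol; 19 phosphonopropanoic acid
Product: 20 O8 2-[bis(2,2,2-trifluoroethoxy)phosphoryl]propanoate of 15 (5R,6S,7R,8R,10R; epimers at the phosphonate carbon)
Conditions: DCC, CH2Cl2, 0 °C to rt, no amine catalyst
Reagents that add atoms: none
Why: Carbodiimide esterification, in which the acidic phosphonoacid is activated by DCC (acylisourea or the derived phosphonoketene) and acylates the only free hydroxyl O8 without a nucleophilic amine that could add to the epoxy acrylate, C8 keeping its configuration.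

Step 13
Reactants: 20 epoxy phosphonate ester
Product: 21 C6 alcohol with H7 on the lower face: 2-(trimethylsilyl)ethyl ester of the ring-complete acid carrying O6–H and the O8 phosphonopropionate and the C15 silyl ether (5R,6S,7S,8R,10R)
Conditions: Pd2(dba)3·CHCl3 (2.5 mol %), n-Bu3P (10 mol %), HCO2H, Et3N, THF, rt
Reagents that add atoms: none
Why: Palladium-catalysed formate hydrogenolysis of an alkenyloxirane, in which zerovalent palladium ionizes the allylic C7–O bond from the face opposite the epoxide and the palladium hydride formed from formate is delivered to the more substituted allyl terminus C7 on the metal-bearing, less hindered lower face, so that C7 is inverted, C11 ends cis to O6 and O8 and the 1,1-disubstituted acrylate alkene is regenerated.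

Step 14
Reactants: 21 C6 alcohol
Product: 22 C6 tert-butyldimethylsilyl ether of 21
Conditions: t-BuMe2SiOTf, 2,6-lutidine, CH2Cl2, −20 to 0 °C
Reagents that add atoms: tert-butyldimethylsilyl trifluoromethanesulfonate, CC(C)(C)[Si](C)(C)OS(=O)(=O)C(F)(F)F
Why: Silylation with the silyl triflate caps the hindered O6–H at once, which blocks lactonization onto C12 and alkoxide formation in the olefination.

Step 15
Reactants: 23 (Z)-but-2-ene-1,4-diyl diacetate
Product: 24 2-oxoethyl acetate
Conditions: O3, CH2Cl2, −78 °C; then Me2S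
Reagents that add atoms: ozone, [O-][O+]=O
Why: Ozonolysis with reductive work-up cleaves the symmetrical alkene into two molecules of the aldehyde.

Step 16
Reactants: 22 bis-silyl phosphonate; 24 2-oxoethyl acetate
Product: 25 fully protected target: 2-(trimethylsilyl)ethyl ester and C6 and C15 bis(tert-butyldimethylsilyl) ether carrying the (Z)-4-acetoxy-2-methylbut-2-enoate at O8
Conditions: KN(SiMe3)2, 18-crown-6, THF, −78 °C; then 24
Reagents that add atoms: none
Why: Still–Gennari olefination, in which the potassium anion of the bis(trifluoroethyl) phosphonate adds to the aldehyde under kinetic control and fast elimination gives the Z-trisubstituted enoate (carbonyl and CH2OAc cis), the epimeric phosphonate carbon becoming sp2.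

Step 17
Reactants: 25 fully protected target
Product: 26 target, 2-[(1S,2S,3R,4R,6R)-6-{[(2Z)-4-acetoxy-2-methylbut-2-enoyl]oxy}-4-ethenyl-2-hydroxy-3-(3-hydroxyprop-1-en-2-yl)-4-methylcyclohexyl]prop-2-enoic acid
Conditions: [(Me2N)3S][Me3SiF2] (excess), DMF–H2O, 0 °C to rt; cold pH 5.5 phosphate work-up
Reagents that add atoms: none
Why: Fluoride-induced desilylation under nearly neutral conditions, in which the Me3Si group of the ester (fragmentation to ethene) and the primary silyl ether should fall first and the very hindered C6 silyl ether last, so that O6–H appears only when C12 is already an unreactive carboxylate and the acetate and enoate esters are spared.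

Compound list
1 | 5-bromo-2H-pyran-2-one | O=C1C=CC(Br)=CO1 | starting material
2 | methacrolein | C=C(C)C=O | starting material
3 | (1R,4R,5S)-7-bromo-5-methyl-3-oxo-2-oxabicyclo[2.2.2]oct-7-ene-5-carbaldehyde | O=C[C@@]1(C)C[C@H]2OC(=O)[C@@H]1C=C2Br | intermediate
4 | (1R,4R,5R)-7-bromo-5-ethenyl-5-methyl-2-oxabicyclo[2.2.2]oct-7-en-3-one | C=C[C@@]1(C)C[C@H]2OC(=O)[C@@H]1C=C2Br | intermediate
5 | (1R,4R,5R)-2-bromo-5-ethenyl-4-[2-hydroxy-1,3-bis(trimethylsilyl)propan-2-yl]-5-methylcyclohex-2-en-1-ol | C=C[C@@]1(C)C[C@@H](O)C(Br)=C[C@H]1C(O)(C[Si](C)(C)C)C[Si](C)(C)C | intermediate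
6 | (1R,4R,5R)-2-bromo-5-ethenyl-5-methyl-4-[3-(trimethylsilyl)prop-1-en-2-yl]cyclohex-2-en-1-ol | C=C[C@@]1(C)C[C@@H](O)C(Br)=C[C@H]1C(=C)C[Si](C)(C)C | intermediate
7 | (1R,4R,5R)-2-bromo-5-ethenyl-5-methyl-4-{2-[(trimethylsilyl)methyl]oxiran-2-yl}cyclohex-2-en-1-ol (both epoxide epimers) | C=C[C@@]1(C)C[C@@H](O)C(Br)=C[C@H]1C2(C[Si](C)(C)C)CO2 | intermediate
8 | (1R,4R,5R)-2-bromo-5-ethenyl-4-(3-hydroxyprop-1-en-2-yl)-5-methylcyclohex-2-en-1-ol | C=C[C@@]1(C)C[C@@H](O)C(Br)=C[C@H]1C(=C)CO | intermediate
9 | (1R,4R,5R)-2-bromo-4-{3-[(tert-butyldimethylsilyl)oxy]prop-1-en-2-yl}-5-ethenyl-5-methylcyclohex-2-en-1-ol | C=C[C@@]1(C)C[C@@H](O)C(Br)=C[C@H]1C(=C)CO[Si](C)(C)C(C)(C)C | intermediate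
10 | propiolic acid | C#CC(=O)O | starting material
11 | 2-(trimethylsilyl)ethanol | OCC[Si](C)(C)C | starting material
12 | 2-(trimethylsilyl)ethyl prop-2-ynoate | C#CC(=O)OCC[Si](C)(C)C | intermediate
13 | 2-(trimethylsilyl)ethyl 2-(tributylstannyl)prop-2-enoate | C=C(C(=O)OCC[Si](C)(C)C)[Sn](CCCC)(CCCC)CCCC | intermediate
14 | 2-(trimethylsilyl)ethyl 2-[(3R,4R,6R)-3-{3-[(tert-butyldimethylsilyl)oxy]prop-1-en-2-yl}-4-ethenyl-6-hydroxy-4-methylcyclohex-1-en-1-yl]prop-2-enoate | C=C[C@@]1(C)C[C@@H](O)C(C(=C)C(=O)OCC[Si](C)(C)C)=C[C@H]1C(=C)CO[Si](C)(C)C(C)(C)C | intermediate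
15 | syn-epoxy alcohol of 14 (C6–C7 epoxide cis to O8; 5R,6S,7R,8R,10R) | C=C[C@@]1(C)C[C@@H](O)[C@@]2(C(=C)C(=O)OCC[Si](C)(C)C)O[C@H]2[C@H]1C(=C)CO[Si](C)(C)C(C)(C)C | intermediate
16 | bis(2,2,2-trifluoroethyl) phosphite | O=[PH](OCC(F)(F)F)OCC(F)(F)F | starting material
17 | benzyl 2-bromopropanoate (racemic) | CC(Br)C(=O)OCc1ccccc1 | starting material
18 | benzyl 2-[bis(2,2,2-trifluoroethoxy)phosphoryl]propanoate (racemic) | CC(C(=O)OCc1ccccc1)P(=O)(OCC(F)(F)F)OCC(F)(F)F | intermediate
19 | 2-[bis(2,2,2-trifluoroethoxy)phosphoryl]propanoic acid (racemic) | CC(C(=O)O)P(=O)(OCC(F)(F)F)OCC(F)(F)F | intermediate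
20 | O8 phosphonopropionate of 15 (epimers at the phosphonate carbon) | C=C[C@@]1(C)C[C@@H](OC(=O)C(C)P(=O)(OCC(F)(F)F)OCC(F)(F)F)[C@@]2(C(=C)C(=O)OCC[Si](C)(C)C)O[C@H]2[C@H]1C(=C)CO[Si](C)(C)C(C)(C)C | intermediate
21 | C6 alcohol after hydrogenolysis (5R,6S,7S,8R,10R; epimers at the phosphonate carbon) | C=C[C@@]1(C)C[C@@H](OC(=O)C(C)P(=O)(OCC(F)(F)F)OCC(F)(F)F)[C@@H](C(=C)C(=O)OCC[Si](C)(C)C)[C@@H](O)[C@H]1C(=C)CO[Si](C)(C)C(C)(C)C | intermediate
22 | C6 tert-butyldimethylsilyl ether of 21 | C=C[C@@]1(C)C[C@@H](OC(=O)C(C)P(=O)(OCC(F)(F)F)OCC(F)(F)F)[C@@H](C(=C)C(=O)OCC[Si](C)(C)C)[C@@H](O[Si](C)(C)C(C)(C)C)[C@H]1C(=C)CO[Si](C)(C)C(C)(C)C | intermediate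
23 | (Z)-but-2-ene-1,4-diyl diacetate | CC(=O)OC/C=C\COC(C)=O | starting material
24 | 2-oxoethyl acetate | CC(=O)OCC=O | intermediate
25 | fully protected target (2-(trimethylsilyl)ethyl ester, C6 and C15 silyl ethers, Z-enoate at O8) | C=C[C@@]1(C)C[C@@H](OC(=O)/C(C)=C\COC(C)=O)[C@@H](C(=C)C(=O)OCC[Si](C)(C)C)[C@@H](O[Si](C)(C)C(C)(C)C)[C@H]1C(=C)CO[Si](C)(C)C(C)(C)C | intermediate
26 | CNP0261293.6 | C=C[C@@]1(C)C[C@@H](OC(=O)/C(C)=C\COC(C)=O)[C@@H](C(=C)C(=O)O)[C@@H](O)[C@H]1C(=C)CO | target

Total step count: 17. Longest linear sequence: 12 steps (1, 2, 3, 4, 5, 8, 9, 12, 13, 14, 16, 17).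

Steps most likely to fail

Step 1. The Lewis-basic pyrone carbonyl may tie up the boron catalyst. The diene may be too weakly nucleophilic at low temperature. Exo/endo or facial selectivity may be poor.
Fallback (known chemistry, racemic cycloaddition plus resolution):
- It sets out from 1 and 2, which are heated without catalyst (CH2Cl2, sealed tube, 80 °C, hydroquinone), as in the known thermal cycloadditions of 5-halo-2-pyrones.
- Chromatography should give the racemic exo adduct, that is 3 together with its mirror image, the ent-exo adduct F1.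
- Condensation with (1R,2R)-N,N'-dimethyl-1,2-diphenylethane-1,2-diamine (molecular sieves, Et2O) should give two diastereomeric imidazolidines, the aminal of 3 F2 and the aminal of the mirror image F3, which are separated on silica.
- Mild two-phase acid hydrolysis of F2 comes back to the route at 3.

Step 13. Hydride may be delivered to the primary terminus C13. Beta-hydride elimination, leakage of the metal to the upper face by pi–sigma–pi isomerization, or lactonization of the freed O6–H may also intervene.
Fallback (rearrangement and reduction instead of allylpalladium chemistry):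
- It sets out from 20. A Meinwald rearrangement (BF3·OEt2, CH2Cl2, −78 °C) opens the epoxide at the tertiary allylic C7 and shifts H6 to the lower face of C7, which gives the C6 ketone F4.
- F4 is reduced at once under Luche conditions (NaBH4, CeCl3·7H2O, MeOH, −78 °C). Hydride should come from the face opposite the three cis substituents.
- This comes back to the route at 21.

Step 17. Early loss of the C6 silyl ether may be followed by lactonization onto the still intact ester. Acid-induced lactonization during work-up, O8-to-O6 acyl migration or loss of the acetate are further risks.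
Fallback (orthogonal reductive unmasking of O6 after the carboxylate is in place):
- It sets out from 21, which is converted with Cl3CCH2OCOCl and pyridine into the C6 trichloroethyl carbonate phosphonate F5.
- Still–Gennari olefination with 24 gives the C6 trichloroethyl carbonate Z-enoate F6.
- Fluoride ([(Me2N)3S][Me3SiF2], DMF) removes only the 2-(trimethylsilyl)ethyl ester and the primary silyl ether and gives the C6 trichloroethyl carbonate hydroxy acid F7.
- Zn dust with NH4OAc in THF–H2O, in which the acid is present as its carboxylate, then frees O6–H and comes back to the route at 26.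

Further compounds
F1 | step 1 | (1S,4S,5R)-7-bromo-5-methyl-3-oxo-2-oxabicyclo[2.2.2]oct-7-ene-5-carbaldehyde (mirror image of 3) | O=C[C@]1(C)C[C@@H]2OC(=O)[C@H]1C=C2Br
F2 | step 1 | (4R,5R)-1,3-dimethyl-4,5-diphenylimidazolidin-2-yl aminal of 3 | CN1[C@H](c2ccccc2)[C@@H](c2ccccc2)N(C)C1[C@@]3(C)C[C@H]4OC(=O)[C@@H]3C=C4Br
F3 | step 1 | (4R,5R)-1,3-dimethyl-4,5-diphenylimidazolidin-2-yl aminal of F1 | CN1[C@H](c2ccccc2)[C@@H](c2ccccc2)N(C)C1[C@]3(C)C[C@@H]4OC(=O)[C@H]3C=C4Br
F4 | step 13 | C6 ketone from hydride shift in 20 | C=C[C@@]1(C)C[C@@H](OC(=O)C(C)P(=O)(OCC(F)(F)F)OCC(F)(F)F)[C@@H](C(=C)C(=O)OCC[Si](C)(C)C)C(=O)[C@H]1C(=C)CO[Si](C)(C)C(C)(C)C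
F5 | step 17 | C6 2,2,2-trichloroethyl carbonate of 21 | C=C[C@@]1(C)C[C@@H](OC(=O)C(C)P(=O)(OCC(F)(F)F)OCC(F)(F)F)[C@@H](C(=C)C(=O)OCC[Si](C)(C)C)[C@@H](OC(=O)OCC(Cl)(Cl)Cl)[C@H]1C(=C)CO[Si](C)(C)C(C)(C)C
F6 | step 17 | C6 2,2,2-trichloroethyl carbonate with the Z-enoate at O8 | C=C[C@@]1(C)C[C@@H](OC(=O)/C(C)=C\COC(C)=O)[C@@H](C(=C)C(=O)OCC[Si](C)(C)C)[C@@H](OC(=O)OCC(Cl)(Cl)Cl)[C@H]1C(=C)CO[Si](C)(C)C(C)(C)C
F7 | step 17 | C6 2,2,2-trichloroethyl carbonate of the target | C=C[C@@]1(C)C[C@@H](OC(=O)/C(C)=C\COC(C)=O)[C@@H](C(=C)C(=O)O)[C@@H](OC(=O)OCC(Cl)(Cl)Cl)[C@H]1C(=C)CO
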